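## The problem

Target 19 is a single cyclobutane ring (C1–C4) with 2,4-dihydroxybenzoyl groups on C1 and C3 and phenyl groups on C2 and C4, the head-to-tail pattern of an enone dimer. All four ring carbons are stereocentres and every neighbouring pair is trans, so the two phenyls share one face and the two aroyl groups the other; the molecule has two mirror planes and is achiral, so only relative configuration has to be controlled. C1 and C3 lie α to carbonyl groups and can be equilibrated; once the phenyls are cis, each carbonyl substituent is most stable trans to both neighbours, so these two centres can be left to thermodynamics. C2 and C4 cannot be epimerised, and their cis relationship, which the centrosymmetric head-to-tail photodimer of a trans-enone lacks, must be fixed in a bond-forming step. The four free phenols and the β-aryl ketones on a strained ring argue for attaching the resorcinol rings last, under acid, and for carrying C1 and C3 as carboxyl groups until then. The enabling feature is that C4 (and by symmetry C2) is a benzylic CH bonded to both carbonyl-bearing carbons C1 and C3: with one extra C1–C3 bond the skeleton is a bicyclo[1.1.0]butane in which C4 and its phenyl bridge the olefinic carbons of a cyclopropene-1,2-dicarboxylate as a benzylidene unit. That extra bond, flanked by two esters, can be removed again by reduction.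

## Retrosynthesis

**Aryl–carbonyl bonds.** Target 19 is cut at the two bonds between the ketone carbons and the resorcinol rings, giving the all-trans diacid 17 and two molecules of resorcinol 18. This cut is preferred to one at the ring–carbonyl bonds because it leaves the ring carbons at an epimerisable, robust oxidation level. It also uses the innate position 4 reactivity of 18, which gives the 2,4-dihydroxy pattern without protecting groups. The forward reaction must be a double acid-mediated C-acylation that does not disturb the ring.

**Ester hydrolysis and the C1/C3 configuration.** Diacid 17 comes from dimethyl ester 15 by hydrolysis through its disodium salt 16. Diester 15 is the thermodynamic member of the cis-diphenyl diester family 14, so the configuration at C1 and C3 need not be set on purpose. Only the cis relationship of the phenyls at C2 and C4 has to be delivered.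

**Adding the C1–C3 bond.** Retrosynthetically, a bond is drawn between C1 and C3 of 14, which gives bicyclobutane diester 13. This adds strain but removes two stereocentres from consideration and turns cis-diphenyl into exo,exo on the folded bicycle. The forward reaction is a two-electron reductive cleavage that must break only the central bond, the one conjugated with both esters.

**Benzylidene disconnection (key).** In 13 the two bonds from C4 to C1 and C3 are cut together. This gives cyclopropene diester 11 and the benzylic ylide 10, which is made from sulfonium salt 3; the forward reaction passes through betaine 12. Cutting one C–C bond at a time leads back to cyclobutane chemistry with no handle on the phenyl relationship. Here both C–C bonds at the benzylic carbon and the second ring form in one operation from an achiral olefin. The forward step must capture a very reactive cyclopropene before it reacts with itself and must place the incoming phenyl exo.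

**Cyclopropene to bromocyclopropane.** Cyclopropene 11 cannot be stored, so it is traced to bromide 9 by loss of HBr across C1–C2. The configuration of 9 is irrelevant because C1 and C2 become trigonal in 11.

**Cyclopropane C1–C2 bond.** Bromide 9 is cut at the bond between its two ester-bearing carbons, which leads through enolate 8 to the acyclic dibromide 7. The neighbouring cut, at the two bonds to the phenyl-bearing carbon, would need a first benzylidene transfer and then a separate enolate bromination. The chosen cut closes the ring with the bromine already in place and keeps the ylide chemistry for the one step that depends on it. The precursor is acyclic and constitutionally symmetrical. The forward reaction must be a single deprotonation and 3-exo-tet closure that stops before further loss of HBr.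

**α-Bromination and the salt.** Dibromide 7 is traced through acid chlorides 6 and 5 to 3-phenylglutaric acid 4 by removal of the two α-bromines. Salt 3 comes from benzyl bromide 1 and dimethyl sulfide 2. Ring carbons C1, C2 and C3 of the target therefore come from C2, C3 and C4 of 4, and C4 with its phenyl comes from 1.

## Roads not taken

**Alternative 1:** The cut is at the two C(sp3)–phenyl bonds. The forward step is a palladium-catalysed, silver-promoted double C–H phenylation of the cis-1,3-bis(quinolin-8-yl amide) A2 with an aryl iodide, each amide directing the metal to the cis hydrogen on C2 and C4. It gives the all-cis diphenyl diamide A1.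

- Merits: the reaction class is established on cyclobutane carboxamides, and the directing geometry forces the two phenyls cis to each other. On that point, the one that matters most, this road is more secure than the chosen plan. It is also shorter on paper: amide formation, arylation, then auxiliary removal with epimerisation to reach diacid 17.
- Weak points: A1 is the most congested isomer. Both amide-bearing carbons must be inverted and two robust quinolinyl amides cleaved from a ring that screens them on both sides. The second arylation must take place next to a phenyl already installed, and stoichiometric silver is consumed.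
- Comparison: the chosen plan builds the ring from 3-phenylglutaric acid 4 and benzyl bromide 1, carries simple methyl esters that hydrolyse easily, and needs no auxiliary and no precious metal. The price is that the phenyl relationship rests on a diastereoselective step without direct precedent.

**Alternative 2:** The cut is at the two ring–carbonyl bonds, with the ester groups kept as traceless activators. The forward step is Lewis-acid-mediated C-acylation of the bis(trimethylsilyl ketene acetal) A3 of a cis-diphenyl diester with 2,4-dimethoxybenzoyl chloride A4, giving the bis(β-keto ester) A5 with two quaternary carbons.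

- Merits: the ketones are made without hot acid, and the aroyl groups enter anti to the phenyls.
- Weak points: A3 has to be made from diester 15 or an epimer of it, so this road solves neither the ring construction nor the phenyl relationship. Two quaternary centres must form between phenyl-bearing carbons, where O-acylation is the likely diversion. Two dealkoxycarbonylations and four O-demethylations follow.
- Comparison: it replaces the two closing steps of the chosen plan by about four and is better in no respect except the avoidance of BF3.

**Alternative 3:** The cut is at the aryl C–O and acyl–aryl C–C bonds of each hydroxyketone. The forward step lets diacid 17 react with 3-chloro-5-methoxybenzyne A7, released by fluoride from the silylaryl triflate A6. Each carboxylate oxygen adds to the aryne and the aryl anion captures the acyl group, giving the bis(6-chloro-2-hydroxy-4-methoxybenzoyl) compound A8.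

- Merits: the conditions are mild and near neutral, gentler on the strained ring than the chosen end-game, and the ortho-hydroxy ketone forms directly.
- Weak points: the chlorine that steers the regiochemistry must be removed afterwards and the methyl ethers cleaved. A6 needs its own multistep synthesis. Simple O-arylation of the acid competes, and it must be suppressed twice in one molecule.
- Comparison: the chosen plan ends in one step from commodity resorcinol 18 with the substitution pattern built in, and has that step economy to set against the milder conditions here.

Key step: step 4

Assumption: because 19 is achiral, the stereodescriptors of its SMILES fix only the relative all-trans arrangement. Chiral intermediates (7, 9, 12) are racemic and, where a configuration is drawn, shown as one enantiomer.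

## Route

Step 1
Reactants: 1 benzyl bromide; 2 dimethyl sulfide
Product: 3 benzyldimethylsulfonium bromide
Conditions: Me2S (2 equiv), acetone, rt, 24 h; filter
Reagents that add atoms: none
Why: SN2 S-alkylation of a thioether by a benzylic bromide (sulfonium salt formation); the salt should crystallise from acetone, which drives the reaction and supplies clean material for step 4.

Step 2
Reactants: 4 3-phenylglutaric acid (3-phenylpentanedioic acid)
Product: 7 dimethyl 2,4-dibromo-3-phenylpentanedioate (diastereomer mixture), via 3-phenylpentanedioyl dichloride 5 (not isolated), via 2,4-dibromo-3-phenylpentanedioyl dichloride 6 (not isolated)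
Conditions: SOCl2 (solvent), cat. DMF, 70 °C; then NBS (2.4 equiv), cat. 48% HBr, 85 °C, dark; concentrate; then MeOH, 0 °C to rt
Reagents that add atoms: N-bromosuccinimide, O=C1CCC(=O)N1Br; methanol, CO
Why: Hell–Volhard–Zelinsky-type α-bromination of an acid chloride in its NBS/HBr variant: each acid chloride terminus of 5 enolises under HBr catalysis and takes up one bromine, and methanolysis of 6 gives the diester directly. The acid-catalysed ionic pathway, run in the dark, is chosen to keep bromine away from the benzylic C3–H and the phenyl ring; the diastereomers of 7 are carried together because all of them converge on cyclopropene 11 in step 4.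

Step 3
Reactants: 7 dimethyl 2,4-dibromo-3-phenylpentanedioate
Product: 9 dimethyl 1-bromo-3-phenylcyclopropane-1,2-dicarboxylate (diastereomer mixture), via lithium bromo ester enolate 8 (not isolated)
Conditions: LiN(SiMe3)2 (1.0 equiv, added slowly to 7), THF, −78 to 0 °C; aq. NH4Cl
Reagents that add atoms: none
Why: Intramolecular enolate C-alkylation (base-induced 1,3-dehydrobromination of an α,α'-dibromoglutarate): enolate 8 displaces the second α-bromide in a 3-exo-tet closure. One equivalent of a non-nucleophilic amide is used because the remaining α-hydrogen of 9 sits on the three-membered ring and is less acidic than the open-chain CHBr hydrogens of 7, which holds back further loss of HBr. All diastereomers of 9 converge on cyclopropene 11.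

Step 4
Reactants: 9 dimethyl 1-bromo-3-phenylcyclopropane-1,2-dicarboxylate; 3 benzyldimethylsulfonium bromide
Product: 13 dimethyl exo,exo-2,4-diphenylbicyclo[1.1.0]butane-1,3-dicarboxylate, via dimethylsulfonium benzylide 10 (not isolated), via cyclopropene diester 11 (not isolated), via sulfonium enolate betaine 12 (not isolated)
Conditions: flask A: 3 (1.1 equiv), KOtBu (1.0 equiv), THF, −78 °C; flask B: 9, KN(SiMe3)2 (1.0 equiv), THF, −78 °C, 15 min; B cannulated into A, −78 to −20 °C; cold filtration through neutral alumina
Reagents that add atoms: none
Why: Proposed new method: KN(SiMe3)2 removes the ester α-hydrogen at C2 of 9 and bromide leaves from C1 (E1cB-type 1,2-elimination), giving 11, whose tetrasubstituted double bond is strained and activated by both esters. Ylide 10 adds through its benzylic carbon to one olefinic carbon to give betaine 12, a cyclopropyl ester enolate; its carbanionic carbon then displaces dimethyl sulfide with inversion in a 3-exo-tet closure, which forms the second three-membered ring and the second C–C bond at the benzylic carbon. The closest known reactions are the Corey–Chaykovsky cyclopropanation of electron-poor alkenes (the same addition and 1,3-displacement, here on a cyclopropene) and the closure of bicyclobutanes by 1,3-displacement from stabilised cyclopropyl carbanions; formal nucleophilic substitution of bromocyclopropanes shows that cyclopropenes generated by base accept nucleophiles at once. The stereocentre that comes from C3 of 11 is set by approach of the ylide anti to the C3 phenyl, which leaves that phenyl exo, and the bridgeheads have no freedom because the fusion can only be cis. The new benzylic centre is set by the configuration of 12 at the sulfonium carbon together with inversion in the closure: the rotamer that closes to the exo product keeps its phenyl away from the ring and its endo hydrogen, and the t-BuOH left from ylide formation can equilibrate the two epimers of 12 by proton transfer at the acidic α-sulfonium position so that the faster exo closure drains both. The selectivity needed is exo,exo, since only that isomer gives cis phenyls after ring opening, whereas exo,endo leads to the trans-diphenyl series. Making 11 with a non-nucleophilic amide base in a separate flask and transferring it cold into 10 keeps the soft ylide away from the α-bromo ester (halophilic attack), avoids alkoxide addition to 11 and limits ene-type self-reaction of 11.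

Step 5
Reactants: 13 dimethyl exo,exo-2,4-diphenylbicyclo[1.1.0]butane-1,3-dicarboxylate
Product: 15 dimethyl all-trans-2,4-diphenylcyclobutane-1,3-dicarboxylate (r-1,t-2,c-3,t-4), via C1/C3-epimeric cis-diphenyl diesters 14 (not isolated)
Conditions: SmI2 (2.5 equiv), HMPA, t-BuOH, THF, −78 to 0 °C; aqueous work-up; then NaOMe (0.5 equiv), MeOH, 65 °C; crystallise
Reagents that add atoms: none
Why: Single-electron reductive cleavage of an acceptor-flanked strained bond, as for ene-diesters and acyl bicyclobutanes: two electrons from divalent samarium break the central bond to a 1,3-bis-enolate, which t-BuOH protonates to 14. NaOMe then equilibrates both α-centres (thermodynamic epimerisation) to the isomer with each ester trans to both neighbouring phenyls. C2 and C4 are untouched, so exo,exo in 13 becomes cis-diphenyl in 15.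

Step 6
Reactants: 15 dimethyl all-trans-2,4-diphenylcyclobutane-1,3-dicarboxylate
Product: 17 all-trans-2,4-diphenylcyclobutane-1,3-dicarboxylic acid, via disodium dicarboxylate 16 (not isolated)
Conditions: NaOH (6 equiv), THF–MeOH–H2O, 65 °C; then 2 M HCl
Reagents that add atoms: sodium hydroxide, [Na+].[OH-]
Why: Saponification by acyl–oxygen cleavage of two secondary methyl esters. The α-centres are already in their thermodynamic configuration, so base cannot erode them.

Step 7
Reactants: 17 all-trans-2,4-diphenylcyclobutane-1,3-dicarboxylic acid; 18 resorcinol
Product: 19 all-trans-1,3-bis(2,4-dihydroxybenzoyl)-2,4-diphenylcyclobutane (r-1,t-2,c-3,t-4; target)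
Conditions: 18 (5 equiv), BF3·OEt2, 85 °C; then aq. NaOAc, 80 °C
Reagents that add atoms: none
Why: Direct BF3-mediated Friedel–Crafts C-acylation of resorcinol by a carboxylic acid (Nencki-type; any aryl ester formed undergoes Fries rearrangement). Attack at position 4 of 18, para to one hydroxyl and ortho to the other, gives the 2,4-dihydroxyphenyl ketone on each side. Enolisation of the new ketones can only return to the all-trans arrangement, which is the thermodynamic one, and aqueous NaOAc hydrolyses the boron chelates.

## Compound list

1 | benzyl bromide | BrCc1ccccc1 | starting material
2 | dimethyl sulfide | CSC | starting material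
3 | benzyldimethylsulfonium bromide | C[S+](C)Cc1ccccc1.[Br-] | intermediate
4 | 3-phenylglutaric acid (3-phenylpentanedioic acid) | OC(=O)CC(c1ccccc1)CC(=O)O | starting material
5 | 3-phenylpentanedioyl dichloride (not isolated) | ClC(=O)CC(c1ccccc1)CC(Cl)=O | intermediate
6 | 2,4-dibromo-3-phenylpentanedioyl dichloride (diastereomer mixture; not isolated) | ClC(=O)C(Br)C(c1ccccc1)C(Br)C(Cl)=O | intermediate
7 | dimethyl 2,4-dibromo-3-phenylpentanedioate (diastereomer mixture, configuration deliberately open) | COC(=O)C(Br)C(c1ccccc1)C(Br)C(=O)OC | intermediate
8 | lithium enolate of 7 (not isolated) | COC([O-])=C(Br)C(c1ccccc1)C(Br)C(=O)OC.[Li+] | intermediate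
9 | dimethyl 1-bromo-3-phenylcyclopropane-1,2-dicarboxylate (racemic mixture of diastereomers, configuration deliberately open) | COC(=O)C1(Br)C(C(=O)OC)C1c1ccccc1 | intermediate
10 | dimethylsulfonium benzylide (ylide of 3; not isolated) | C[S+](C)[CH-]c1ccccc1 | intermediate
11 | dimethyl 3-phenylcycloprop-1-ene-1,2-dicarboxylate (not isolated) | COC(=O)C1=C(C(=O)OC)C1c1ccccc1 | intermediate
12 | betaine: C2 enolate of dimethyl 1-[(dimethylsulfonio)(phenyl)methyl]-3-phenylcyclopropane-1,2-dicarboxylate, sulfonium arm trans to the C3 phenyl, epimer that closes to exo phenyl (racemic; not isolated) | C[S+](C)[C@@H](c1ccccc1)[C@@]2(C(=O)OC)[C@H](c3ccccc3)C2=C([O-])OC | intermediate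
13 | dimethyl exo,exo-2,4-diphenylbicyclo[1.1.0]butane-1,3-dicarboxylate (achiral) | c1ccccc1[C@@H]2[C@@]3(C(=O)OC)[C@H](c4ccccc4)[C@@]23C(=O)OC | intermediate
14 | dimethyl c-2,c-4-diphenylcyclobutane-1,3-dicarboxylate, mixture of C1/C3 epimers, phenyls cis (not isolated) | COC(=O)C1[C@H](c2ccccc2)C(C(=O)OC)[C@@H]1c1ccccc1 | intermediate
15 | dimethyl all-trans-2,4-diphenylcyclobutane-1,3-dicarboxylate (r-1,t-2,c-3,t-4) | COC(=O)[C@H]1[C@H](c2ccccc2)[C@@H](C(=O)OC)[C@@H]1c1ccccc1 | intermediate
16 | disodium all-trans-2,4-diphenylcyclobutane-1,3-dicarboxylate (not isolated) | [Na+].[Na+].[O-]C(=O)[C@H]1[C@H](c2ccccc2)[C@@H](C([O-])=O)[C@@H]1c1ccccc1 | intermediate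
17 | all-trans-2,4-diphenylcyclobutane-1,3-dicarboxylic acid (r-1,t-2,c-3,t-4) | OC(=O)[C@H]1[C@H](c2ccccc2)[C@@H](C(=O)O)[C@@H]1c1ccccc1 | intermediate
18 | resorcinol | Oc1cccc(O)c1 | starting material
19 | all-trans-1,3-bis(2,4-dihydroxybenzoyl)-2,4-diphenylcyclobutane (r-1,t-2,c-3,t-4) | O=C(c1ccc(O)cc1O)[C@H]1[C@H](c2ccccc2)[C@@H](C(=O)c2ccc(O)cc2O)[C@@H]1c1ccccc1 | target

## Step count and risks

Total: 7 steps. Longest linear sequence: 6 steps, from 3-phenylglutaric acid 4 to 19 (steps 2 to 7). Salt 3 is made in step 1 and enters at step 4; resorcinol 18 enters at step 7.

**Step 4 (key step).** The most likely failures are three: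
- bonding through the wrong face of the ylide carbon, which places the new phenyl endo, because nothing but sterics separates the two epimers of betaine 12;
- diversion of the betaine before closure by proton transfer or rearrangement of the sulfonium ylide;
- ene-type self-reaction of cyclopropene 11 before it is captured.

The fallback sets out from 9 and returns at 13. A Reformatsky reaction of 9 with benzaldehyde (Zn, THF) gives the carbinol dimethyl 1-[hydroxy(phenyl)methyl]-3-phenylcyclopropane-1,2-dicarboxylate F1. Its diastereomers are separated, and the one with the carbinol arm trans to the ring phenyl is converted with MsCl/Et3N at −20 °C into the methanesulfonate dimethyl 1-[(methylsulfonyloxy)(phenyl)methyl]-3-phenylcyclopropane-1,2-dicarboxylate F2, which is used at once. KN(SiMe3)2 at −78 °C then deprotonates C2, and the cyclopropyl carbanion displaces methanesulfonate with inversion, the 1,3-elimination used for sulfonyl bicyclobutanes. Each carbinol epimer should give one bicyclobutane epimer, so the exo series can be selected at the carbinol stage. No free cyclopropene and no ylide is involved.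

**Step 5.** Electron transfer to the hindered diester may be slow, or a benzylic side bond may cleave in competition with the central bond, since both modes release similar strain. The fallback sets out from 13 and returns at 14. Radical strain-release addition of thiophenol (PhSH, AIBN, 60 °C) across the central bond should give dimethyl c-2,c-4-diphenyl-1-(phenylsulfanyl)cyclobutane-1,3-dicarboxylate F3. Raney Ni in ethanol then removes sulfur to give the epimer mixture 14, which is equilibrated with NaOMe as in the route.

**Step 2.** Radical-chain bromination at the benzylic C3–H or electrophilic bromination of the phenyl ring may compete with α-bromination, and the second α-bromination may stall. The fallback sets out from 4 and returns at 7, and moves the bromination to low temperature. Fischer esterification (MeOH, H2SO4) gives dimethyl 3-phenylpentanedioate F4. LiN(iPr)2 (2.2 equiv) in the presence of Me3SiCl at −78 °C converts it into the bis(trimethylsilyl ketene acetal) 1,5-dimethoxy-3-phenyl-1,5-bis(trimethylsilyloxy)penta-1,4-diene F5. NBS in THF at −78 °C then brominates both ketene acetal carbons to give 7.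

**Step 3.** Further loss of HBr from 9 under the basic conditions, followed by consumption of the resulting cyclopropene, is the main danger; intermolecular condensation of enolate 8 is a second one. The fallback sets out from 7 and returns at 9, and separates ring closure from bromination. Zinc dust in THF should insert into one C–Br bond and close the ring by displacement of the other bromide (reductive 1,3-elimination), giving dimethyl 3-phenylcyclopropane-1,2-dicarboxylate F6, which has no leaving group and cannot eliminate. LiN(iPr)2 at −78 °C then gives the lithium ester enolate F7, and inverse addition to BrCCl2CCl2Br installs the bromine to give 9.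

**Step 7.** The second acylation may stall, O-acylation may occur without rearrangement, or the strained ring may suffer acid-induced damage at 85 °C. The fallback sets out from 17 and returns at 19. Oxalyl chloride with catalytic DMF gives all-trans-2,4-diphenylcyclobutane-1,3-dicarbonyl dichloride F8. AlCl3-mediated Friedel–Crafts acylation of 1,3-dimethoxybenzene at 0 °C gives all-trans-1,3-bis(2,4-dimethoxybenzoyl)-2,4-diphenylcyclobutane F9. BBr3 in CH2Cl2 cleaves the four methyl ethers.

## Further compounds

F1 | step 4 | dimethyl 1-[hydroxy(phenyl)methyl]-3-phenylcyclopropane-1,2-dicarboxylate (carbinol arm trans to the C3 phenyl; C2 either epimer) | O[C@@H](c1ccccc1)[C@@]2(C(=O)OC)[C@H](c3ccccc3)C2C(=O)OC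
F2 | step 4 | dimethyl 1-[(methylsulfonyloxy)(phenyl)methyl]-3-phenylcyclopropane-1,2-dicarboxylate (same configuration as F1) | CS(=O)(=O)O[C@@H](c1ccccc1)[C@@]2(C(=O)OC)[C@H](c3ccccc3)C2C(=O)OC
F3 | step 5 | dimethyl c-2,c-4-diphenyl-1-(phenylsulfanyl)cyclobutane-1,3-dicarboxylate (phenyls cis; C1/C3 open) | COC(=O)C1(Sc2ccccc2)[C@H](c2ccccc2)C(C(=O)OC)[C@@H]1c1ccccc1
F4 | step 2 | dimethyl 3-phenylpentanedioate | COC(=O)CC(c1ccccc1)CC(=O)OC
F5 | step 2 | 1,5-dimethoxy-3-phenyl-1,5-bis(trimethylsilyloxy)penta-1,4-diene (bis(trimethylsilyl ketene acetal) of F4; double-bond geometry open) | COC(O[Si](C)(C)C)=CC(c1ccccc1)C=C(OC)O[Si](C)(C)C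
F6 | step 3 | dimethyl 3-phenylcyclopropane-1,2-dicarboxylate (configuration open) | COC(=O)C1C(C(=O)OC)C1c1ccccc1
F7 | step 3 | lithium ester enolate of F6 | COC([O-])=C1C(C(=O)OC)C1c1ccccc1.[Li+]
F8 | step 7 | all-trans-2,4-diphenylcyclobutane-1,3-dicarbonyl dichloride | ClC(=O)[C@H]1[C@H](c2ccccc2)[C@@H](C(Cl)=O)[C@@H]1c1ccccc1
F9 | step 7 | all-trans-1,3-bis(2,4-dimethoxybenzoyl)-2,4-diphenylcyclobutane | O=C(c1ccc(OC)cc1OC)[C@H]1[C@H](c2ccccc2)[C@@H](C(=O)c2ccc(OC)cc2OC)[C@@H]1c1ccccc1
A1 | alternative 1 | all-cis 2,4-diphenyl-N1,N3-di(quinolin-8-yl)cyclobutane-1,3-dicarboxamide | O=C(Nc1cccc2cccnc12)[C@H]1[C@@H](c2ccccc2)[C@@H](C(=O)Nc2cccc3cccnc23)[C@H]1c1ccccc1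
A2 | alternative 1 | cis-N1,N3-di(quinolin-8-yl)cyclobutane-1,3-dicarboxamide | O=C(Nc1cccc2cccnc12)[C@H]1C[C@@H](C(=O)Nc2cccc3cccnc23)C1
A3 | alternative 2 | bis(trimethylsilyl ketene acetal) of dimethyl cis-2,4-diphenylcyclobutane-1,3-dicarboxylate | COC(O[Si](C)(C)C)=C1[C@H](c2ccccc2)C(=C(OC)O[Si](C)(C)C)[C@@H]1c1ccccc1
A4 | alternative 2 | 2,4-dimethoxybenzoyl chloride | COc1ccc(C(=O)Cl)c(OC)c1
A5 | alternative 2 | dimethyl 1,3-bis(2,4-dimethoxybenzoyl)-2,4-diphenylcyclobutane-1,3-dicarboxylate (aroyl groups trans to both phenyls) | COC(=O)[C@@]1(C(=O)c2ccc(OC)cc2OC)[C@@H](c2ccccc2)[C@](C(=O)OC)(C(=O)c2ccc(OC)cc2OC)[C@H]1c1ccccc1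
A6 | alternative 3 | 2-chloro-4-methoxy-6-(trimethylsilyl)phenyl trifluoromethanesulfonate | COc1cc(Cl)c(OS(=O)(=O)C(F)(F)F)c([Si](C)(C)C)c1
A7 | alternative 3 | 3-chloro-5-methoxybenzyne | COC1=CC#CC(Cl)=C1
A8 | alternative 3 | all-trans 1,3-bis(6-chloro-2-hydroxy-4-methoxybenzoyl)-2,4-diphenylcyclobutane | O=C(c1c(O)cc(OC)cc1Cl)[C@H]2[C@H](c3ccccc3)[C@@H](C(=O)c3c(O)cc(OC)cc3Cl)[C@@H]2c2ccccc2
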